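| flask | D | X | L | remark |
|---|---|---|---|---|
| alder | 20 mM | 1 equiv | 0.2 mol% | the very flask that is asked about, followed so far |
| elm | 20 mM | 1 equiv | 0.3 mol% | run made earlier |
| flask | 20 mM | 1.00 equiv | 0.2 mol% |  |

| run | time / min | G / % | D / % |
|---|---|---|---|
| alder | 0.667 | 1.4 | 98.9 |
| alder | 2.00 | 1.8 | 97.4 |
| alder | 4.00 | 3.8 | 96.1 |
| alder | 5.00 | 5.0 | 96.7 |
| alder | 8.00 | 7.8 | 92.7 |
| alder | 10.0 | 7.3 | 91.3 |
| elm | 6.00 | 8.3 | 92.3 |
| elm | 12.0 | 17.2 | 84.3 |
| elm | 20.0 | 25.9 | 74.8 |
| elm | 25.0 | 33.4 | 69.0 |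
| elm | 30.0 | 35.7 | 63.5 |
| elm | 40.0 | 44.5 | 54.8 |

(scatter of a reading: 1 percentage point)

- the numbers in the tables scatter with a standard deviation of 1 percentage point
- no earlier run changes the charge of X; that part of a forecast is a guess

- factor on the rate of making G when 20 % of the D are converted if X is charged twice over
- factor on the rate when 20 % of the D are converted if L is charged at 2 mol% instead

**Two turnovers.** After 10.0 min the alder readings showed 8.70 % of D, the substrate, gone. Divided by the time and the loading of L, the catalyst, that gave 4.35 min⁻¹, the turnover frequency τ, meaning D used per minute per L charged. The elm readings, with 0.3 mol% of L, showed a like share, 7.70 %, gone after 6.00 min, which gave a reading of τ = 4.28 min⁻¹.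

**My reckoning.** The two readings stand in the ratio 0.984, though each loss carries a scatter of 1 percentage point. I therefore took τ as unchanged by the loading, so I reckoned the rate in step with the charge of L and the factor for 2 mol% as 10.0. No earlier run changes X, so I reckoned nothing for it.

**The forecast.** It gave 12 for L, above my figure, and 1.5 for X, saying: “My guess is in between”.

**The result.** The flask gave 11.6 for L and 0.926 for X.

    Q → L + J (k = 0.688 s⁻¹)
    D + L ⇌ Z (K = 180 M⁻¹, k = 31.2 M⁻¹ s⁻¹)
    X + L ⇌ Q (K = 24.0 M⁻¹, k = 22.8 M⁻¹ s⁻¹)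
    Z → L + G (k = 0.129 s⁻¹)
    L ⇌ E (K = 2.60, k = 4.05 × 10⁻⁴ s⁻¹)

**Where they part.** At 20 % conversion, after 23.5 min, this flask made G at τ = 3.75 min⁻¹, counted per L charged, a later moment than the 4.35 min⁻¹ read in alder over its first 10.0 min. With 2 mol% of L, τ was 4.36 min⁻¹, faster than in this flask. At 21.8 min in this flask, the forward step to Z, the D-bound form, taken alone, gave L a half-life of 1.4 s, against 31 min for D. After 25.0 min in this flask, Z held 47.7 % of the catalyst, Q, the X-bound form, 6.88 %, free L 29.3 % and E, the form outside the round, 16.1 %.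

The numbers in the tables come from a simulation with constants of no real substance, and the scatter is random.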